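**Strategy**

The 2-pyranone is cut at C2–C3 and O1–C2. The lactone carbonyl C2 is a single carbon at the carboxylic acid level, bonded to congested C3, which carries the 1,1-dimethylallyl group. C3–C6 form a benzoyl-capped 1,3-diketone whose only terminal acidic site is C3. The key step therefore adds carbon dioxide to the terminal carbon of the dilithium dianion of 5,5-dimethyl-1-phenylhept-6-ene-1,3-dione. This creates the C2–C3 bond and completes the carbon skeleton of the ring in one operation, without ring closure. The diketone comes from one Claisen condensation. Dehydrative lactonisation, acylation of the C4 hydroxyl with silyl-protected 3-hydroxy-3-methylbutanoic acid and desilylation complete the route.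

Key step: step 2

Remark: the target has no stereocentre; the one stereocentre of acid 6 is formed racemic and becomes sp2 in step 3. LiN(iPr)2 is taken as a purchased solution.

**Route**

Step 1
Reactants: 1 acetophenone; 2 methyl 3,3-dimethylpent-4-enoate
Product: 3 5,5-dimethyl-1-phenylhept-6-ene-1,3-dione
Conditions: NaH (2.2 equiv), 2 (1.5 equiv), THF, reflux, slow addition of 1; then aq HCl, 0 °C
Reagents that add atoms: none
Why: Crossed Claisen condensation in which the sodium enolate of 1 attacks the ester carbonyl of 2 and the second equivalent of NaH removes the acidic central proton of the new 1,3-diketone, which drives the equilibrium, while slow addition of 1 suppresses its self-aldol and the neopentyl-type α-CH2 of 2 disfavours ester self-condensation.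

Step 2
Reactants: 3 5,5-dimethyl-1-phenylhept-6-ene-1,3-dione; 4 carbon dioxide
Product: 6 2-(2-methylbut-3-en-2-yl)-3,5-dioxo-5-phenylpentanoic acid (racemic), via dilithium dienediolate 5 (not isolated)
Conditions: LiN(iPr)2 (2.5 equiv), THF, −78 → 0 °C; cannulate into THF saturated with dry CO2, −78 °C; cold 1 M HCl to pH 2, 0 °C, cold extraction, no heating, used at once
Reagents that add atoms: none
Why: The first equivalent of amide base removes a proton from the doubly activated central CH2 (future C5) and the second can only take one from the CH2 beside the quaternary carbon (future C3), since the benzoyl terminus has no α-hydrogen, so dienediolate 5 carries its most basic carbon at that terminus. This last-formed site adds to carbon dioxide, a small linear electrophile that tolerates the neopentyl-type congestion, forming the C2–C3 bond and a lithium carboxylate that is inert to further attack. The closest known reaction type is the terminal carboxylation of 1,3-diketone dianions to 3,5-diketo acids, the established precursors of 4-hydroxy-2-pyranones. No ring is closed in this step. The new stereocentre at the carboxyl-bearing carbon is formed racemic and needs no control, because it is enolisable and becomes the sp2 carbon C3 in step 3. The selectivity required is terminal over central carbon attack (and carbon over oxygen), secured by the higher basicity and nucleophilicity of the terminal carbanion compared with the delocalised central diketonate and by the reversibility of O-carboxylation, while transfer into excess carbon dioxide at low temperature limits proton exchange and cold acidification limits decarboxylation.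

Step 3
Reactants: 6 2-(2-methylbut-3-en-2-yl)-3,5-dioxo-5-phenylpentanoic acid
Product: 8 4-hydroxy-3-(2-methylbut-3-en-2-yl)-6-phenyl-2H-pyran-2-one, via mixed trifluoroacetic anhydride 7 (not isolated)
Conditions: (CF3CO)2O (3 equiv), CH2Cl2, 0 °C, short; then MeOH/H2O, 0 °C
Reagents that add atoms: none
Why: Dehydrative lactonisation of a 3,5-diketo acid, in which the carboxyl is activated as mixed anhydride 7 and the enol oxygen of the benzoyl carbonyl (future O1) attacks it in a 6-exo-trig closure that forms O1–C2 and, after tautomerisation, the 4-hydroxy-2-pyranone faster than the β-keto acid can lose carbon dioxide; the short cold exposure to acid should leave the monosubstituted vinyl group untouched and the aqueous methanol quench cleaves any trifluoroacetate on the C4 oxygen.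

Step 4
Reactants: 9 3-hydroxy-3-methylbutanoic acid
Product: 11 3-methyl-3-[(triethylsilyl)oxy]butanoic acid, via bis(triethylsilyl) derivative 10 (not isolated)
Conditions: Et3SiOTf (2.3 equiv), 2,6-lutidine (3 equiv), CH2Cl2, 0 °C → rt; then THF/H2O/AcOH, 0 °C
Reagents that add atoms: triethylsilyl trifluoromethanesulfonate, CC[Si](CC)(CC)OS(=O)(=O)C(F)(F)F
Why: Silylation of a tertiary alcohol with a silyl triflate and a hindered pyridine base gives bis-silyl compound 10, whose silyl ester is far more labile than the tertiary silyl ether and is hydrolysed selectively by water attacking silicon to release the free acid.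

Step 5
Reactants: 8 4-hydroxy-3-(2-methylbut-3-en-2-yl)-6-phenyl-2H-pyran-2-one; 11 3-methyl-3-[(triethylsilyl)oxy]butanoic acid
Product: 13 3-(2-methylbut-3-en-2-yl)-2-oxo-6-phenyl-2H-pyran-4-yl 3-methyl-3-[(triethylsilyl)oxy]butanoate, via O-acylisourea 12 (not isolated)
Conditions: 11, DCC (1.2 equiv), CH2Cl2, 0 °C; then 8, DMAP (0.2 equiv), 0 °C → rt
Reagents that add atoms: none
Why: Steglich esterification in which DMAP relays the acyl group from O-acylisourea 12 to the acidic C4 enol oxygen, as is usual for 4-hydroxy-2-pyranones, while the quaternary substituent at C3 blocks the O-to-C acyl shift that DMAP otherwise triggers in 4-acyloxy-2-pyranones, and the tertiary silyl ether prevents the acid from acylating itself.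

Step 6
Reactants: 13 3-(2-methylbut-3-en-2-yl)-2-oxo-6-phenyl-2H-pyran-4-yl 3-methyl-3-[(triethylsilyl)oxy]butanoate
Product: 14 3-(2-methylbut-3-en-2-yl)-2-oxo-6-phenyl-2H-pyran-4-yl 3-hydroxy-3-methylbutanoate (target)
Conditions: HF·pyridine, pyridine/THF, 0 °C → rt; pH 7 phosphate buffer work-up
Reagents that add atoms: none
Why: Fluoride-driven cleavage of the Si–O bond under buffered, weakly acidic conditions frees the tertiary alcohol, and these conditions are chosen because the enol ester (a vinylogous anhydride) would be at risk with basic fluoride sources, whereas it and the vinyl group should be inert to buffered hydrogen fluoride.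

**Compound list**

1 | acetophenone | CC(=O)c1ccccc1 | starting material
2 | methyl 3,3-dimethylpent-4-enoate | C=CC(C)(C)CC(=O)OC | starting material
3 | 5,5-dimethyl-1-phenylhept-6-ene-1,3-dione (largely enolised; drawn as the diketone) | C=CC(C)(C)CC(=O)CC(=O)c1ccccc1 | intermediate
4 | carbon dioxide | O=C=O | starting material
5 | dilithium 5,5-dimethyl-1-phenylhepta-1,3,6-triene-1,3-bis(olate), the dianion of 3 | [Li+].[Li+].C=CC(C)(C)C=C([O-])C=C([O-])c1ccccc1 | intermediate
6 | 2-(2-methylbut-3-en-2-yl)-3,5-dioxo-5-phenylpentanoic acid (racemic) | C=CC(C)(C)C(C(=O)O)C(=O)CC(=O)c1ccccc1 | intermediate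
7 | 2-(2-methylbut-3-en-2-yl)-3,5-dioxo-5-phenylpentanoic trifluoroacetic anhydride | C=CC(C)(C)C(C(=O)OC(=O)C(F)(F)F)C(=O)CC(=O)c1ccccc1 | intermediate
8 | 4-hydroxy-3-(2-methylbut-3-en-2-yl)-6-phenyl-2H-pyran-2-one | C=CC(C)(C)c1c(O)cc(-c2ccccc2)oc1=O | intermediate
9 | 3-hydroxy-3-methylbutanoic acid | CC(C)(O)CC(=O)O | starting material
10 | triethylsilyl 3-methyl-3-[(triethylsilyl)oxy]butanoate | CC[Si](CC)(CC)OC(C)(C)CC(=O)O[Si](CC)(CC)CC | intermediate
11 | 3-methyl-3-[(triethylsilyl)oxy]butanoic acid | CC[Si](CC)(CC)OC(C)(C)CC(=O)O | intermediate
12 | N,N'-dicyclohexyl-O-{3-methyl-3-[(triethylsilyl)oxy]butanoyl}isourea | CC[Si](CC)(CC)OC(C)(C)CC(=O)OC(=NC1CCCCC1)NC1CCCCC1 | intermediate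
13 | 3-(2-methylbut-3-en-2-yl)-2-oxo-6-phenyl-2H-pyran-4-yl 3-methyl-3-[(triethylsilyl)oxy]butanoate | C=CC(C)(C)c1c(OC(=O)CC(C)(C)O[Si](CC)(CC)CC)cc(-c2ccccc2)oc1=O | intermediate
14 | 3-(2-methylbut-3-en-2-yl)-2-oxo-6-phenyl-2H-pyran-4-yl 3-hydroxy-3-methylbutanoate | C=CC(C)(C)c1c(OC(=O)CC(C)(C)O)cc(-c2ccccc2)oc1=O | target

**Step count**

Total step count: 6. Longest linear sequence: 5 steps (steps 1, 2, 3, 5, 6); step 4 is a one-step side branch.

**Steps most likely to fail**

Step 2. The second deprotonation at the CH2 next to the quaternary carbon may be incomplete, proton exchange may quench the terminal carbanion before it meets carbon dioxide, or the β-keto acid may lose carbon dioxide during acidification and isolation. The fallback sets out from ester 2 and forms the C5–C6 bond instead, so that no free β-keto acid arises. The lithium enolate of 2 (LiN(iPr)2, THF, −78 °C, two equivalents of enolate per acyl chloride) is C-acetylated with acetyl chloride to methyl 2-acetyl-3,3-dimethylpent-4-enoate F1. Its dianion (NaH, then n-BuLi, THF, 0 °C) is acylated at the terminal methyl with methyl benzoate to methyl 2-(2-methylbut-3-en-2-yl)-3,5-dioxo-5-phenylpentanoate F2. Heating F2 with DBU in toluene should close the lactone with loss of methanol, and the fallback comes back to the route at pyranone 8.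

Step 5. O-acylation of the hindered, weakly nucleophilic C4 enol may be slow, which would allow the activated acid to rearrange to an unreactive N-acylurea or the acyl group to settle on the C2 oxygen. The fallback sets out from acid 11. It is converted under neutral conditions with 1-chloro-N,N,2-trimethylprop-1-en-1-amine (CH2Cl2, 0 °C) into 3-methyl-3-[(triethylsilyl)oxy]butanoyl chloride F3. F3 is added to pyranone 8 with triethylamine in CH2Cl2 at −20 → 0 °C (acylation of the preformed ammonium enolate by an acyl chloride), and the fallback comes back at ester 13.

Step 6. Removal of the tertiary silyl ether may be slow, and forcing it may cause acyl cleavage of the enol ester or β-elimination of the freed tertiary alcohol. The fallback avoids protection altogether: it sets out from pyranone 8 and unprotected acid 9, which are coupled directly with DCC and catalytic DMAP in CH2Cl2 at 0 °C, relying on the low nucleophilicity of the tertiary hydroxyl (the risk there is competing self-acylation to a β-lactone). It arrives directly at target 14, and no compound outside the compound list arises (F0).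

**Further compounds**

F1 | step 2 | methyl 2-acetyl-3,3-dimethylpent-4-enoate (racemic) | C=CC(C)(C)C(C(C)=O)C(=O)OC
F2 | step 2 | methyl 2-(2-methylbut-3-en-2-yl)-3,5-dioxo-5-phenylpentanoate (racemic) | C=CC(C)(C)C(C(=O)OC)C(=O)CC(=O)c1ccccc1
F3 | step 5 | 3-methyl-3-[(triethylsilyl)oxy]butanoyl chloride | CC[Si](CC)(CC)OC(C)(C)CC(Cl)=O
F0 | step 6 | none | none
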